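**Retrosynthetic overview**
1. Target 7 ⇐ γ-benzoyloxy enal 6 by aldehyde-to-acid oxidation (carboxyl C–O bond made last).
2. 6 ⇐ enal 5 by the key C1–O bond: a catalytic vinylogous (γ) benzoyloxylation that also sets C1 (proposed new step).
3. 5 ⇐ mono-ene epoxide 3 by allylic C15–H oxidation (C15–O bond), which turns the ring-trans C2=C3 bond into the ring-cis one.
4. 3 ⇐ epoxide 2 ⇐ α-humulene 1: chemoselective saturation of C9=C10, then enantioselective C6/C7 epoxidation (two C–O bonds, sets C6 and C7).
5. Ring order: the eleven-membered carbocycle is taken intact from 1 (no C–C bond is formed); the oxirane is the only ring made, in step 1.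

Assumption: α-humulene (CAS 6753-98-6) is accepted as a commercial bulk terpene. Humulane numbering is used throughout: C11 = CMe2 (C12, C13), C1 next to it (benzoate carbon), C2=C3 with C15 on C3, C6/C7 = epoxide with C14 on C7.

**Step 1**
Reactants: 1 α-humulene
Product: 2 (6R,7R)-6,7-epoxyhumula-2,9-diene
Conditions: D-fructose-derived Shi ketone (0.3 equiv), Oxone (2KHSO5·KHSO4·K2SO4; 1.1 equiv KHSO5), K2CO3, Bu4NHSO4 (cat.), MeCN/DMM, aq. Na2B4O7 buffer (pH 10.5), 0 °C
Reagents that add atoms: potassium peroxymonosulfate (KHSO5) [K+].[O-]S(=O)(=O)OO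
Why: Shi asymmetric epoxidation; the chiral dioxirane attacks the most nucleophilic and least hindered trisubstituted olefin C6=C7 (C2=C3 is flanked by the neopentyl C1, C9=C10 is only disubstituted) through the spiro transition state, which for E-trisubstituted olefins with the D-fructose ketone gives the (R,R)-epoxide and so sets C6 and C7.

**Step 2**
Reactants: 2 (6R,7R)-6,7-epoxyhumula-2,9-diene
Product: 3 (2E,6R,7R)-6,7-epoxyhumul-2-ene
Conditions: 2-nitrobenzenesulfonyl hydrazide (2.5 equiv, in portions), Et3N, CH2Cl2, rt, GC control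
Reagents that add atoms: none
Why: Diimide reduction (concerted syn transfer of H2) is roughly ten times faster for a 1,2-disubstituted olefin than for a trisubstituted one, so C9=C10 is saturated while C2=C3 and the epoxide, which diimide does not touch, remain.

**Step 3**
Reactants: 3 (2E,6R,7R)-6,7-epoxyhumul-2-ene
Product: 5 (2E,6R,7R)-6,7-epoxyhumul-2-en-15-al, via allylic alcohol 4 (not isolated)
Conditions: SeO2 (0.3 equiv), t-BuOOH (5.5 M in decane, 2.5 equiv), CH2Cl2, 0 °C → rt; then activated MnO2 (20 equiv), same flask, rt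
Reagents that add atoms: tert-butyl hydroperoxide CC(C)(C)OO (oxygen source, delivered through selenium dioxide O=[Se]=O)
Why: SeO2 allylic oxidation (ene reaction, then [2,3]-sigmatropic shift) at the C15 methyl, whose hydrogens align freely with the π-bond; the [2,3] shift re-forms C2=C3 with CH2OH trans to C1 (ring-cis), as in the known conversion of the epoxy-germacranolide parthenolide into melampomagnolide B, where a comparable trisubstituted epoxide survives, and MnO2 then oxidises the allylic alcohol 4 to the enal.

**Step 4**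
Reactants: 5 (2E,6R,7R)-6,7-epoxyhumul-2-en-15-al
Product: 6 (1R,2E,6R,7R)-1-benzoyloxy-6,7-epoxyhumul-2-en-15-al
Conditions: 9-amino-9-deoxy-epi-quinine or 9-amino-9-deoxy-epi-quinidine (20 mol%, matched pseudoenantiomer), PhCO2H (40 mol%), (BzO)2 (1.3 equiv), BHT (10 mol%), THF, 0 °C → rt
Reagents that add atoms: dibenzoyl peroxide O=C(OOC(=O)c1ccccc1)c1ccccc1
Why: Proposed new method: amine-catalysed vinylogous (γ) benzoyloxylation of a macrocyclic α-branched enal. The primary amine condenses with the C15 aldehyde, and loss of a C1 proton from the iminium gives the N–C15=C3–C2=C1 dienamine. Its α-carbon C3 is fully substituted and blocked, so the γ-carbon C1 attacks the O–O bond of dibenzoyl peroxide (held by a hydrogen bond to the protonated quinuclidine) in an SN2-at-oxygen step that expels benzoate; hydrolysis of the re-formed conjugated iminium releases 6 and the catalyst. C1 is set in this C–O bond-forming step by delivery to the exposed peripheral face of the ring C1=C2 bond, with the amine chosen as the matched catalyst for 1R; this facial assignment is a hypothesis to be confirmed on the product. The 2E ring-cis enal is the thermodynamic geometry to which iminium and dienamine equilibrate, and the weak acid co-catalyst leaves the epoxide alone. Closest known reaction types: amine-catalysed α-benzoyloxylation of aldehydes and ketones with dibenzoyl peroxide, and dienamine γ-functionalisation of α-branched enals with carbon and nitrogen electrophiles.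

**Step 5**
Reactants: 6 (1R,2E,6R,7R)-1-benzoyloxy-6,7-epoxyhumul-2-en-15-al
Product: 7 (1R,2E,6R,7R)-1-benzoyloxy-6,7-epoxyhumul-2-en-15-oic acid
Conditions: NaClO2, NaH2PO4, 2-methyl-2-butene, t-BuOH/H2O (4:1), 0 °C → rt
Reagents that add atoms: sodium chlorite [Na+].[O-]Cl=O
Why: Pinnick oxidation converts only the aldehyde into the acid under buffered conditions (pH about 4) with hypochlorite scavenged, so the benzoate, the epoxide, the olefin geometry and all three stereocentres are untouched.

**Compound list**
1 | α-humulene, (2E,6E,9E)-humula-2,6,9-triene = (1E,4E,8E)-2,6,6,9-tetramethylcycloundeca-1,4,8-triene | CC1(C)/C=C/C/C(C)=C/CC/C(C)=C/C1 | starting material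
2 | (6R,7R)-6,7-epoxyhumula-2,9-diene (2E,9E; trans-epoxide) = (1R,3E,7E,11R)-1,5,5,8-tetramethyl-12-oxabicyclo[9.1.0]dodeca-3,7-diene | CC1(C)/C=C/C[C@@]2(C)O[C@@H]2CC/C(C)=C/C1 | intermediate
3 | (2E,6R,7R)-6,7-epoxyhumul-2-ene (C9–C10 saturated; C2=C3 ring-trans, C1 and C4 on opposite sides) | CC1(C)CCC[C@@]2(C)O[C@@H]2CC/C(C)=C/C1 | intermediate
4 | (2E,6R,7R)-6,7-epoxyhumul-2-en-15-ol (C2=C3 ring-cis: C1 and C4 on the same side, CH2OH trans to C1) | CC1(C)CCC[C@@]2(C)O[C@@H]2CC/C(CO)=C\C1 | intermediate (not isolated)
5 | (2E,6R,7R)-6,7-epoxyhumul-2-en-15-al (ring-cis enal, CHO trans to C1) | CC1(C)CCC[C@@]2(C)O[C@@H]2CC/C(C=O)=C\C1 | intermediate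
6 | (1R,2E,6R,7R)-1-benzoyloxy-6,7-epoxyhumul-2-en-15-al | CC1(C)CCC[C@@]2(C)O[C@@H]2CC/C(C=O)=C\[C@H]1OC(=O)c1ccccc1 | intermediate
7 | (1R,2E,6R,7R)-1-benzoyloxy-6,7-epoxyhumul-2-en-15-oic acid (CNP0377917.1) | CC1(C)CCC[C@@]2(C)O[C@@H]2CC/C(C(=O)O)=C\[C@H]1OC(=O)c1ccccc1 | target

**Step count and risks**
Total steps: 5. Longest linear sequence: 5 (from α-humulene).

The three steps most likely to fail:

Step 4 (proposed new step). Possible failures are oxidation of the amine instead of carbon, slow dienamine formation at the neopentyl C1, or the wrong C1 epimer; the matched pseudoenantiomer of the amine is assigned by a test reaction. The fallback uses known chemistry, sets out from 5 and comes back at 6. Compound 5 is silylated (TBSOTf, Et3N, CH2Cl2, −78 °C) to the silyl dienol ether (6R,7R)-15-(tert-butyldimethylsilyloxy)-6,7-epoxyhumula-1,3(15)-diene F4. Vinylogous Rubottom oxidation with dimethyldioxirane (acetone, −78 → −40 °C, aqueous work-up, which removes the silyl group) oxidises the γ-carbon. It gives (1R,2E,6R,7R)-6,7-epoxy-1-hydroxyhumul-2-en-15-al F5 and its epimer (1S,2E,6R,7R)-6,7-epoxy-1-hydroxyhumul-2-en-15-al F6, which are separated by chromatography. F5 is benzoylated (BzCl, DMAP, pyridine, 0 °C) to 6.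

Step 3. SeO2 may attack the ring CH2 at C4 instead of C15, or the double bond may not turn ring-cis. The fallback sets out from 3 and comes back at 4. A Schenck ene reaction (O2, visible light, tetraphenylporphyrin, CH2Cl2, 0 °C) gives (6R,7R)-6,7-epoxy-2-hydroperoxyhumul-3(15)-ene F2 as a C2-epimer mixture. It is reduced in the same flask with PPh3 to (6R,7R)-6,7-epoxyhumul-3(15)-en-2-ol F3. A 1,3-transposition of the allylic alcohol catalysed by O3ReOSiPh3 (2 mol%, Et2O, 0 °C) then gives the thermodynamically preferred primary, trisubstituted allylic alcohol 4, which is oxidised with MnO2 to 5 as in step 3.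

Step 1. The enantioselectivity of the Shi epoxidation on a flexible medium-ring triene may be insufficient, and some 2,3-epoxide or bis-epoxide may form. The fallback sets out from 1 and comes back at 2. Peracid epoxidation (mCPBA 0.95 equiv, NaHCO3, CH2Cl2, −20 °C), which is known to favour C6=C7, gives the racemate, that is 2 together with (6S,7S)-6,7-epoxyhumula-2,9-diene F1. The enantiomers are separated by preparative chiral supercritical-fluid chromatography (cellulose tris(3,5-dimethylphenylcarbamate) phase, CO2/i-PrOH), and (6R,7R)-2 is carried on.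

**Further compounds**
F1 | step 1 | (6S,7S)-6,7-epoxyhumula-2,9-diene (enantiomer of 2) | CC1(C)/C=C/C[C@]2(C)O[C@H]2CC/C(C)=C/C1
F2 | step 3 | (6R,7R)-6,7-epoxy-2-hydroperoxyhumul-3(15)-ene (C2-epimer mixture) | CC1(C)CCC[C@@]2(C)O[C@@H]2CCC(=C)C(OO)C1
F3 | step 3 | (6R,7R)-6,7-epoxyhumul-3(15)-en-2-ol (C2-epimer mixture) | CC1(C)CCC[C@@]2(C)O[C@@H]2CCC(=C)C(O)C1
F4 | step 4 | (6R,7R)-15-(tert-butyldimethylsilyloxy)-6,7-epoxyhumula-1,3(15)-diene (double-bond geometry not controlled) | CC1(C)CCC[C@@]2(C)O[C@@H]2CCC(=CO[Si](C)(C)C(C)(C)C)C=C1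
F5 | step 4 | (1R,2E,6R,7R)-6,7-epoxy-1-hydroxyhumul-2-en-15-al | CC1(C)CCC[C@@]2(C)O[C@@H]2CC/C(C=O)=C\[C@H]1O
F6 | step 4 | (1S,2E,6R,7R)-6,7-epoxy-1-hydroxyhumul-2-en-15-al | CC1(C)CCC[C@@]2(C)O[C@@H]2CC/C(C=O)=C\[C@@H]1O
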